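## Structural features

The target is a 2,3-trans-dihydroflavonol: a chroman-4-one in which the 5,7-dihydroxylated benzo ring A is fused to the pyranone ring C, with ring B attached at C2. Ring B is a fully loaded resorcinol, with hydroxyls at C2' and C4', prenyl groups at C3' and C5', and hydrogen only at C6'. The only stereocentres are the adjacent C2 (benzylic aryl ether carbon) and C3 (secondary carbinol alpha to the C4 ketone), both R and trans to each other. Assignment of the target SMILES gives (2R,3R), and the acyclic aldol drawn for the key step carries the same two centres with retention, so no structure needed correction. The fragile parts are the prenyl alkenes next to phenols (acid closes them to chromans, hydrogenation is excluded), the C2–O1 bond (base can open ring C towards a chalcone, and the electron-rich ring B can ionise C2), the enolisable C3, and the oxidation-prone polyphenol. The real difficulty is to set C2 and C3 in the absolute sense next to a hindered, electron-rich ring B, with protecting groups that can leave without strong acid, base or reduction. The key step uses the fact that C3 bears oxygen and lies between the C4 carbonyl and the C2 carbinol: C3 can be a carbene carbon that receives its oxygen from an alcohol and C2 from the ring B aldehyde in one event. The C4 carbonyl, ortho to C8a, then activates a fluoride on ring A for closure of ring C through O1–C8a.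

Abbreviations: MOM = methoxymethyl, PMB = 4-methoxybenzyl.

## Logic of the disconnections

**20 from 19.** The four phenolic O–CH2 acetal bonds are cut. The phenols must pass organolithium, carbenoid and fluoride-releasing steps, and an acetal survives all three and leaves without hydrogenation or strong base. The gain is that the polyphenol appears only in the last operation. The forward step must use acid mild enough not to close a prenyl group onto a neighbouring phenol.

**19 from 18.** The C3–O–CH2 bond of the benzyl-type ether is cut. The C3 oxygen has to be capped while ring C closes, or it would compete for the fluoroarene in a five-membered closure. The cap is the alcohol component of the key step, so it costs no step to install. The forward cleavage must single out the anisyl CH2 beside the electron-rich ring B and its benzylic–allylic CH2 groups.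

**18 from 17.** The O1–C8a aryl ether bond is cut. The C4 carbonyl is ortho to C8a, so a fluoride there can be displaced by the C2 hydroxyl without touching any bond at C2 or C3. The 2,3-trans ring thus becomes an anti acyclic aldol, and the problem reduces to acyclic stereocontrol. The forward step needs substitution by the alkoxide to be faster than retro-aldol cleavage, and a base that does not epimerise the product.

**17 from 6, 16 and 15.** The C2–C3 bond and the C3–O bond are cut. C3 becomes the carbene carbon of 6, its oxygen comes from 16 and C2 is the formyl carbon of 15. This gives two aromatic halves of similar size and a simple alcohol; both stereocentres arise here and no ring is formed. The forward step demands that aldol-type trapping of the ylide beats proton shift, that a chiral cocatalyst sets the anti relationship and the absolute sense, and that the carbenoid ignores the prenyl alkenes.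

**6 from 3 (through 4 and 5).** The C=N2 bond is cut. A methyl ketone is the simplest precursor of a terminal diazoketone and avoids an acid chloride, which the acetals would not tolerate. The forward step must activate the methyl group transiently, since direct diazo transfer to a simple ketone fails.

**3 from 2.** Two O–CH2 acetal bonds are cut, leaving a free dihydroxy ketone. The demand is that the hydrogen-bonded ortho hydroxyl is also alkylated.

**2 from 1.** The aryl–acyl C–C bond is cut, leading to a symmetrical fluororesorcinol. The acylation must go para to one hydroxyl and next to fluorine, and not between the two hydroxyls.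

**15 from 13 (through 14).** The aryl–CHO bond is cut, with bromine marking the position. The demand is a clean bromine–lithium exchange on a ring that carries two prenyl groups.

**13 from 11 and 9 (through 12).** The aryl–CH2 bond of the C5' prenyl group is cut. The two remaining bromines of 11 are equivalent, so the forward step only has to stop at mono-exchange.

**11 from 8 and 9 (through 10).** The aryl–CH2 bond of the C3' prenyl group is cut. The forward step must exchange the bromine that lies between the two acetal oxygens in preference to the two flanking ones.

**8 from 7.** Two O–CH2 acetal bonds are cut. 7 carries a bromine at every position of ring B that later needs a carbon substituent, so the substitution pattern is bought and not built.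

## Other disconnections considered

**Alternative 1:** Here ring B itself is cut, at C5'–C6' and C2'–C3', into 2,10-dimethylundeca-2,9-dien-6-one (A1) and diethyl ethoxymethylenemalonate (A2).

- **Forward key step.** The enolate of A1 adds to A2 with loss of ethoxide, the second alpha carbon acylates on an ester, and the ring aromatises to ethyl 2,4-dihydroxy-3,5-diprenylbenzoate (A3).
- **In favour.** The substitution pattern of ring B follows from the connectivity of a symmetrical ketone, and no cryogenic organometallic step is needed. On regiochemical certainty this is better than steps 5 and 6 of the chosen plan.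
- **Against.** It supplies only ring B and says nothing about C2 and C3. A3 is an ester that needs protection, reduction and reoxidation before it reaches 15, and A1 is not an article of commerce. Enolates of simple ketones often close onto such malonates through oxygen to give 2-pyranones; carbon closure needs the less acidic, substituted second alpha position to react.
- **Comparison.** On structure the two plans are equal, since both end at the same ring B aldehyde. On mechanism the exchange chemistry of the chosen plan is the more predictable. On step economy the alternative needs about six or seven steps to 15 against four. It could replace steps 4 to 7 without touching the key step.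

**Alternative 2:** Here the C3–C4 bond is cut, giving the dialdehyde A4, in which a ring A salicylaldehyde oxygen carries the ring B arylacetaldehyde unit.

- **Forward key step.** A chiral triazolylidene carbene turns the ring A aldehyde into an acyl anion equivalent that adds to the alpha-aryloxy aldehyde. This closes ring C while C2 equilibrates through the enol, and gives the tetra-MOM ether A5, which is identical with 19.
- **In favour.** Ring C and both stereocentres are made in one metal-free catalytic step, so it builds more per step than the chosen key step, which closes no ring. The product is already 19, so the endgame is one step shorter and needs no oxidant. It also avoids base-mediated closure of a retro-aldol-prone aldol. On these three points it is better than the chosen plan.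
- **Against.** A4 is hard to make and to keep. The donor aldehyde on ring A is di-ortho-substituted and electron-rich, so formation of the acyl anion equivalent would be slow. The aliphatic aldehyde could take the donor role and give the transposed acyloin. The product acyloin can tautomerise under the basic conditions. The dynamic resolution asks the catalyst to tell apart an aryl and an aryloxy group of similar size at C2. Related closures onto ketones are well established; closure onto an enolisable aldehyde is less so.
- **Comparison.** Both plans set two stereocentres in one step and both rest on demanding selectivity. A4 needs about five further steps from 15, so the overall count is similar, but the route is more linear and commits the valuable ring B material earlier.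

**Alternative 3:** Here ring A is cut at C4a–C5 and unfolded into the acetonide-protected triketo ester A6.

- **Forward key step.** The C4a carbanion of A6 attacks the terminal ester carbon, and the resulting cyclohexanetrione enolises to the acylphloroglucinol A7.
- **In favour.** The diol of A6 has the syn relationship, because ring C would later close at C2 with inversion, or through a ring B-stabilised cation in which C3 dictates the trans outcome. That diol could come from an auxiliary-controlled syn-glycolate aldol with 15, which is better precedented than the chosen key step. On security of stereocontrol the alternative is the better plan. It also needs no diazo compound and no fluoroarene.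
- **Against.** A6 is a tetracarbonyl chain that must be assembled by polyanion acylation of an epimerisable alpha-alkoxy acyl unit. Aldol folding to a resorcylate competes with the Claisen folding. The strongly basic medium threatens C3 and can open the dioxolane by beta-elimination. After A7, an acetonide and two acetals must still be removed in acid and ring C closed.
- **Comparison.** The chosen plan is convergent, whereas this one is linear from 15 and runs to about seven to nine steps. Its stereochemistry is more secure, but its ring construction is less so.

Key step: step 8

Remark: 5-fluorobenzene-1,3-diol, 2,4,6-tribromoresorcinol, prenyl bromide and 4-methoxybenzyl alcohol are taken as purchased; starting from the fluororesorcinol instead of its dimethyl ether saves a demethylation.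

Remark: the sense of induction of the zirconium BINOLate with this ortho-alkoxy aldehyde cannot be predicted with certainty; the ligand is used as the enantiomer that a model run shows to deliver the drawn configuration.

## Route

Step 1
Reactants: 1 5-fluorobenzene-1,3-diol
Product: 2 1-(2-fluoro-4,6-dihydroxyphenyl)ethanone
Conditions: AcOH (1.5 equiv), BF3·OEt2 (as medium), 90 °C; aq. NaOAc, then MeOH/H2O, reflux
Reagents that add atoms: acetic acid, CC(=O)O
Why: Nencki-type Friedel–Crafts acylation of a resorcinol; as with resorcinol itself the acyl group should enter para to one hydroxyl and ortho to the other, next to the small fluorine, and not between the two hydroxyls, and any symmetrical isomer is removed at this stage.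

Step 2
Reactants: 2 1-(2-fluoro-4,6-dihydroxyphenyl)ethanone
Product: 3 1-[2-fluoro-4,6-bis(methoxymethoxy)phenyl]ethanone
Conditions: NaH (2.4 equiv), THF/DMF, 0 °C; MOMCl (2.6 equiv), 0 °C to rt
Reagents that add atoms: chloromethyl methyl ether, COCCl
Why: Williamson-type O-alkylation of both phenoxides; the hydrogen-bonded ortho hydroxyl needs full deprotonation to react, and the far less acidic methyl ketone is not enolised by this amount of base.

Step 3
Reactants: 3 1-[2-fluoro-4,6-bis(methoxymethoxy)phenyl]ethanone
Product: 6 2-diazo-1-[2-fluoro-4,6-bis(methoxymethoxy)phenyl]ethanone, via lithium enolate 4 (not isolated), via trifluoroacetyl ketone 5 (not isolated)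
Conditions: LiN(SiMe3)2 (1.1 equiv), THF, −78 °C; CF3CO2CH2CF3 (1.2 equiv), −78 °C; aq. NH4Cl, crude 5 used directly; 4-acetamidobenzenesulfonyl azide (1.5 equiv), Et3N (1.5 equiv), H2O (1 equiv), MeCN, rt
Reagents that add atoms: 4-acetamidobenzenesulfonyl azide, CC(=O)Nc1ccc(cc1)S(=O)(=O)N=[N+]=[N-]; 2,2,2-trifluoroethyl trifluoroacetate, O=C(OCC(F)(F)F)C(F)(F)F (its atoms stay only in 5)
Why: Regitz-type deacylative diazo transfer: the kinetic enolate 4 is C-trifluoroacetylated to the activated diketone 5, which takes the diazo group from the sulfonyl azide and loses the trifluoroacetyl group as the N-sulfonyl amide; the aryl fluoride and the acetals are inert at −78 °C and towards Et3N.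

Step 4
Reactants: 7 2,4,6-tribromobenzene-1,3-diol
Product: 8 1,3,5-tribromo-2,4-bis(methoxymethoxy)benzene
Conditions: MOMCl (2.6 equiv), i-Pr2NEt (3 equiv), CH2Cl2, 0 °C to rt
Reagents that add atoms: chloromethyl methyl ether, COCCl
Why: O-alkylation of the two acidic, bromine-flanked phenols; the acetals tolerate organolithium reagents and later stabilise the adjacent aryllithiums by chelation.

Step 5
Reactants: 8 1,3,5-tribromo-2,4-bis(methoxymethoxy)benzene, 9 1-bromo-3-methylbut-2-ene (prenyl bromide)
Product: 11 1,5-dibromo-2,4-bis(methoxymethoxy)-3-(3-methylbut-2-en-1-yl)benzene, via aryllithium 10 (not isolated)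
Conditions: n-BuLi (1.05 equiv), THF, −78 °C; CuBr·SMe2 (20 mol%), 9 (1.3 equiv), −78 to 0 °C
Reagents that add atoms: none
Why: Bromine–lithium exchange followed by copper-catalysed allylic substitution at the primary carbon of 9; exchange is expected at the bromine between the two OMOM groups, because that aryllithium is stabilised by two ortho oxygens and that C–Br bond is the most crowded, and the copper catalyst suppresses reverse-prenyl and Wurtz products.

Step 6
Reactants: 11 1,5-dibromo-2,4-bis(methoxymethoxy)-3-(3-methylbut-2-en-1-yl)benzene, 9 1-bromo-3-methylbut-2-ene (prenyl bromide)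
Product: 13 1-bromo-2,4-bis(methoxymethoxy)-3,5-bis(3-methylbut-2-en-1-yl)benzene, via aryllithium 12 (not isolated)
Conditions: n-BuLi (1.0 equiv), THF, −78 °C; CuBr·SMe2 (20 mol%), 9 (1.3 equiv), −78 to 0 °C
Reagents that add atoms: none
Why: The same exchange and allylation on one of two equivalent bromines; one equivalent of n-BuLi should stop at mono-exchange because an aryllithium resists a second exchange on the same ring, and exchange at −78 °C is much faster than deprotonation of the benzylic–allylic CH2.

Step 7
Reactants: 13 1-bromo-2,4-bis(methoxymethoxy)-3,5-bis(3-methylbut-2-en-1-yl)benzene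
Product: 15 2,4-bis(methoxymethoxy)-3,5-bis(3-methylbut-2-en-1-yl)benzaldehyde, via aryllithium 14 (not isolated)
Conditions: n-BuLi (1.1 equiv), THF, −78 °C; DMF (3 equiv), −78 to 0 °C; aq. NH4Cl
Reagents that add atoms: N,N-dimethylformamide, CN(C)C=O
Why: Bromine–lithium exchange and Bouveault-type formylation; the hemiaminal alkoxide is stable until the quench, so over-addition is excluded, and the prenyl groups are inert.

Step 8
Reactants: 6 2-diazo-1-[2-fluoro-4,6-bis(methoxymethoxy)phenyl]ethanone, 16 (4-methoxyphenyl)methanol, 15 2,4-bis(methoxymethoxy)-3,5-bis(3-methylbut-2-en-1-yl)benzaldehyde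
Product: 17 (2R,3R)-3-[2,4-bis(methoxymethoxy)-3,5-bis(3-methylbut-2-en-1-yl)phenyl]-1-[2-fluoro-4,6-bis(methoxymethoxy)phenyl]-3-hydroxy-2-[(4-methoxybenzyl)oxy]propan-1-one
Conditions: Rh2(OAc)4 (2 mol%), Zr(OtBu)4/3,3'-diiodo-BINOL (1:2, 20 mol% Zr, ligand antipode that gives the 2R,3R aldol, pre-formed, volatiles removed), 16 (1.3 equiv), 15 (1.0 equiv), 4 Å MS, CH2Cl2, 0 °C; 6 (1.3 equiv) added over 3 h
Reagents that add atoms: none
Why: Rh2(OAc)4 (divalent rhodium) expels N2 from 6 and gives an electrophilic rhodium carbenoid at the future C3; the hydroxyl oxygen of 16 adds to it and the protic oxonium ylide so formed (equivalently its enol tautomer) is a nucleophilic enol equivalent. Before the 1,2-proton shift can turn it into the plain O–H insertion product, the ylide carbon adds to the formyl carbon of 15, which is bound and activated by the chiral tetravalent zirconium BINOLate (two-point binding through C=O and the ortho OMOM oxygen is possible), so that C3–O and C2–C3 form in one event. The closest known reaction type is the three-component aldol-type coupling of a diazo carbonyl compound, an alcohol and an aldehyde under cooperative catalysis by Rh2(OAc)4 and a chiral Lewis acid. No ring is closed in this step. The carbinol stereocentre (flavanone C2) is controlled by the BINOLate pocket, which leaves one face of the bound aldehyde open; the ether stereocentre (flavanone C3) is controlled by the open, antiperiplanar transition state typical of this catalyst type, which sets the PMBO group anti to the new hydroxyl, the relationship that becomes 2,3-trans after ring closure. The step needs trapping to beat proton shift, which the Lewis acid activation of the electron-rich, hindered aldehyde and the slow addition of 6 into excess activated 15 are meant to secure. It also needs O–H capture to beat cyclopropanation of the prenyl alkenes and attack of the carbenoid on the neighbouring OMOM oxygen, which the nucleophilicity and excess of 16 should secure; t-butoxide ligands on zirconium are chosen so that no competing primary alcohol is released, and the aryl fluoride is a spectator.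

Step 9
Reactants: 17 (2R,3R)-3-[2,4-bis(methoxymethoxy)-3,5-bis(3-methylbut-2-en-1-yl)phenyl]-1-[2-fluoro-4,6-bis(methoxymethoxy)phenyl]-3-hydroxy-2-[(4-methoxybenzyl)oxy]propan-1-one
Product: 18 (2R,3R)-2-[2,4-bis(methoxymethoxy)-3,5-bis(3-methylbut-2-en-1-yl)phenyl]-3-[(4-methoxybenzyl)oxy]-5,7-bis(methoxymethoxy)-2,3-dihydro-4H-chromen-4-one
Conditions: Cs2CO3 (1.2 equiv), DMF, 0 °C, then rt if needed
Reagents that add atoms: none
Why: Intramolecular nucleophilic aromatic substitution (addition–elimination): the C2 alkoxide attacks the fluorine-bearing carbon ortho to the ketone, the negative charge resting on the acyl-bearing carbon and on CH positions (both OMOM groups are meta to fluorine), and fluoride leaves to close the six-membered ring C. No bond at C2 or C3 is broken, so the anti aldol should map onto the 2,3-trans chromanone with both large groups equatorial, and the PMB ether keeps the C3 oxygen from a competing five-membered closure.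

Step 10
Reactants: 18 (2R,3R)-2-[2,4-bis(methoxymethoxy)-3,5-bis(3-methylbut-2-en-1-yl)phenyl]-3-[(4-methoxybenzyl)oxy]-5,7-bis(methoxymethoxy)-2,3-dihydro-4H-chromen-4-one
Product: 19 (2R,3R)-2-[2,4-bis(methoxymethoxy)-3,5-bis(3-methylbut-2-en-1-yl)phenyl]-3-hydroxy-5,7-bis(methoxymethoxy)-2,3-dihydro-4H-chromen-4-one
Conditions: DDQ (1.3 equiv), CH2Cl2/pH 7 phosphate buffer (10:1), 0 °C
Reagents that add atoms: none
Why: Oxidative PMB ether cleavage: DDQ abstracts hydride from the anisyl CH2 through a charge-transfer complex, water adds to the oxocarbenium ion and the hemiacetal collapses to 19 and 4-methoxybenzaldehyde; cold, buffered conditions are chosen to spare the acetals and the prenyl CH2 groups.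

Step 11
Reactants: 19 (2R,3R)-2-[2,4-bis(methoxymethoxy)-3,5-bis(3-methylbut-2-en-1-yl)phenyl]-3-hydroxy-5,7-bis(methoxymethoxy)-2,3-dihydro-4H-chromen-4-one
Product: 20 (2R,3R)-2-[2,4-dihydroxy-3,5-bis(3-methylbut-2-en-1-yl)phenyl]-3,5,7-trihydroxy-2,3-dihydro-4H-chromen-4-one (cathayanon I)
Conditions: 3 M aq. HCl/MeOH (1:4), rt to 40 °C, stopped at full conversion
Reagents that add atoms: none
Why: Acid-catalysed acetal exchange with methanol removes the four MOM groups; the acetal next to the C4 carbonyl and the two ring B acetals flanked by ortho substituents are especially labile, which should allow conditions mild enough for the prenyl groups. The trans (2R,3R) arrangement is the thermodynamically preferred one, so reversible ionisation at C2 should not cost stereochemical purity.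

## Compound list

1 | 5-fluorobenzene-1,3-diol | Oc1cc(O)cc(F)c1 | starting material
2 | 1-(2-fluoro-4,6-dihydroxyphenyl)ethanone | CC(=O)c1c(F)cc(O)cc1O | intermediate
3 | 1-[2-fluoro-4,6-bis(methoxymethoxy)phenyl]ethanone | CC(=O)c1c(F)cc(OCOC)cc1OCOC | intermediate
4 | lithium 1-[2-fluoro-4,6-bis(methoxymethoxy)phenyl]ethenolate | [Li]OC(=C)c1c(F)cc(OCOC)cc1OCOC | intermediate (not isolated)
5 | 4,4,4-trifluoro-1-[2-fluoro-4,6-bis(methoxymethoxy)phenyl]butane-1,3-dione | O=C(CC(=O)C(F)(F)F)c1c(F)cc(OCOC)cc1OCOC | intermediate (not isolated)
6 | 2-diazo-1-[2-fluoro-4,6-bis(methoxymethoxy)phenyl]ethanone | [N-]=[N+]=CC(=O)c1c(F)cc(OCOC)cc1OCOC | intermediate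
7 | 2,4,6-tribromobenzene-1,3-diol (2,4,6-tribromoresorcinol) | Oc1c(Br)cc(Br)c(O)c1Br | starting material
8 | 1,3,5-tribromo-2,4-bis(methoxymethoxy)benzene | COCOc1c(Br)cc(Br)c(OCOC)c1Br | intermediate
9 | 1-bromo-3-methylbut-2-ene (prenyl bromide) | CC(C)=CCBr | starting material
10 | [3,5-dibromo-2,6-bis(methoxymethoxy)phenyl]lithium | [Li]c1c(OCOC)c(Br)cc(Br)c1OCOC | intermediate (not isolated)
11 | 1,5-dibromo-2,4-bis(methoxymethoxy)-3-(3-methylbut-2-en-1-yl)benzene | COCOc1c(Br)cc(Br)c(OCOC)c1CC=C(C)C | intermediate
12 | [5-bromo-2,4-bis(methoxymethoxy)-3-(3-methylbut-2-en-1-yl)phenyl]lithium | [Li]c1cc(Br)c(OCOC)c(CC=C(C)C)c1OCOC | intermediate (not isolated)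
13 | 1-bromo-2,4-bis(methoxymethoxy)-3,5-bis(3-methylbut-2-en-1-yl)benzene | CC(C)=CCc1cc(Br)c(OCOC)c(CC=C(C)C)c1OCOC | intermediate
14 | [2,4-bis(methoxymethoxy)-3,5-bis(3-methylbut-2-en-1-yl)phenyl]lithium | [Li]c1cc(CC=C(C)C)c(OCOC)c(CC=C(C)C)c1OCOC | intermediate (not isolated)
15 | 2,4-bis(methoxymethoxy)-3,5-bis(3-methylbut-2-en-1-yl)benzaldehyde | CC(C)=CCc1cc(C=O)c(OCOC)c(CC=C(C)C)c1OCOC | intermediate
16 | (4-methoxyphenyl)methanol (4-methoxybenzyl alcohol) | COc1ccc(CO)cc1 | starting material
17 | (2R,3R)-3-[2,4-bis(methoxymethoxy)-3,5-bis(3-methylbut-2-en-1-yl)phenyl]-1-[2-fluoro-4,6-bis(methoxymethoxy)phenyl]-3-hydroxy-2-[(4-methoxybenzyl)oxy]propan-1-one | CC(C)=CCc1cc([C@@H](O)[C@@H](OCc2ccc(OC)cc2)C(=O)c2c(F)cc(OCOC)cc2OCOC)c(OCOC)c(CC=C(C)C)c1OCOC | intermediate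
18 | (2R,3R)-2-[2,4-bis(methoxymethoxy)-3,5-bis(3-methylbut-2-en-1-yl)phenyl]-3-[(4-methoxybenzyl)oxy]-5,7-bis(methoxymethoxy)-2,3-dihydro-4H-chromen-4-one | CC(C)=CCc1cc([C@H]2Oc3cc(OCOC)cc(OCOC)c3C(=O)[C@@H]2OCc2ccc(OC)cc2)c(OCOC)c(CC=C(C)C)c1OCOC | intermediate
19 | (2R,3R)-2-[2,4-bis(methoxymethoxy)-3,5-bis(3-methylbut-2-en-1-yl)phenyl]-3-hydroxy-5,7-bis(methoxymethoxy)-2,3-dihydro-4H-chromen-4-one | CC(C)=CCc1cc([C@H]2Oc3cc(OCOC)cc(OCOC)c3C(=O)[C@@H]2O)c(OCOC)c(CC=C(C)C)c1OCOC | intermediate
20 | (2R,3R)-2-[2,4-dihydroxy-3,5-bis(3-methylbut-2-en-1-yl)phenyl]-3,5,7-trihydroxy-2,3-dihydro-4H-chromen-4-one (cathayanon I) | CC(C)=CCc1cc([C@H]2Oc3cc(O)cc(O)c3C(=O)[C@@H]2O)c(O)c(CC=C(C)C)c1O | target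

## Step count and least certain steps

Total step count: 11. Longest linear sequence: 8 steps (steps 4 to 11, from 7 to 20); the ring A branch (steps 1 to 3) joins at step 8.

**Step 8 (key step).**
- What may go wrong: proton shift in the oxonium ylide may outrun addition to the aldehyde, because the aldehyde is electron-rich and flanked by two ortho substituents. Facial or anti/syn selectivity may be poor for the same reason. The carbenoid may be captured within the molecule by the neighbouring acetal oxygen.
- Tolerable error: a fault confined to C3 would be expected to be correctable after step 9, since the trans chromanone is the more stable epimer.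
- Fallback: separate the two bond formations. It sets out from 6 and 16, which under Rh2(OAc)4 alone (CH2Cl2, rt) should give the plain O–H insertion product 1-[2-fluoro-4,6-bis(methoxymethoxy)phenyl]-2-[(4-methoxybenzyl)oxy]ethanone F1. Me3SiOTf/Et3N (CH2Cl2, 0 °C) converts this into (Z)-{1-[2-fluoro-4,6-bis(methoxymethoxy)phenyl]-2-[(4-methoxybenzyl)oxy]ethenyl}oxy(trimethyl)silane F2. A Mukaiyama aldol addition of F2 to 15 under an anti-selective chiral zirconium BINOLate catalyst (Zr(OtBu)4, 3,3'-diiodo-BINOL, n-PrOH, H2O, toluene, 0 °C) comes back to the route at 17.

**Step 9.**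
- What may go wrong: the alkoxide may fragment by retro-aldol cleavage faster than it displaces fluoride, because the aldehyde it would release is stabilised. Excess base may also enolise C3 of the product and open ring C by beta-elimination, eroding C2.
- Fallback: a base-free, fluoride-chain closure. It sets out from 17, which is silylated (Me3SiCl, imidazole, CH2Cl2) to (2R,3R)-3-[2,4-bis(methoxymethoxy)-3,5-bis(3-methylbut-2-en-1-yl)phenyl]-1-[2-fluoro-4,6-bis(methoxymethoxy)phenyl]-2-[(4-methoxybenzyl)oxy]-3-[(trimethylsilyl)oxy]propan-1-one F3. Catalytic Bu4N[Ph3SiF2] in THF then unmasks the alkoxide a little at a time, and each substitution releases the fluoride that desilylates the next molecule. This comes back at 18.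

**Step 10.**
- What may go wrong: hydride abstraction by DDQ at the benzylic–allylic CH2 of the prenyl groups or at C2–H, since ring B is about as electron-rich as the anisyl group.
- Fallback: non-oxidative, chelation-assisted cleavage. It sets out from 18; MgBr2·OEt2 and Me2S in CH2Cl2 at rt should bind the C4 carbonyl and the C3 ether oxygen and transfer the benzyl group to sulfur. It comes back at 19 and makes no new compound (F0).

**Step 11.**
- What may go wrong: acid-catalysed closure of a prenyl group onto a freed neighbouring phenol (chroman formation) or hydration of the alkenes before the last acetal has gone.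
- Fallback: aprotic Lewis acid transfer of the MOM groups to a thiol. It sets out from 19; ZnBr2 and n-PrSH in CH2Cl2 at 0 °C for minutes come back at 20 and make no new compound (F0).

**Step 5.**
- What may go wrong: exchange at a flanking bromine in place of the central one, or halogen scrambling between aryllithium and unreacted 8. This would place the formyl group between the two oxygens at the end.
- Fallback: fix the central position before any choice exists. It sets out from 7:
  - Na2SO3/NaOH in aqueous MeOH should remove the two bromines para to hydroxyl and leave 2-bromobenzene-1,3-diol F4.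
  - MOMCl/i-Pr2NEt gives 2-bromo-1,3-bis(methoxymethoxy)benzene F5.
  - Exchange of the single bromine (n-BuLi, −78 °C) and prenylation with 9 under CuBr·SMe2 catalysis give 1,3-bis(methoxymethoxy)-2-(3-methylbut-2-en-1-yl)benzene F6.
  - Directed ortho-metalation next to an OMOM group (n-BuLi, TMEDA, THF, −20 °C) and prenylation with 9 give 1,3-bis(methoxymethoxy)-2,4-bis(3-methylbut-2-en-1-yl)benzene F7.
  - A second ortho-metalation at the only remaining CH next to an OMOM group, followed by DMF, comes back to the route at 15.

## Further compounds

F1 | step 8 | 1-[2-fluoro-4,6-bis(methoxymethoxy)phenyl]-2-[(4-methoxybenzyl)oxy]ethanone | COc1ccc(COCC(=O)c2c(F)cc(OCOC)cc2OCOC)cc1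
F2 | step 8 | (Z)-{1-[2-fluoro-4,6-bis(methoxymethoxy)phenyl]-2-[(4-methoxybenzyl)oxy]ethenyl}oxy(trimethyl)silane | COc1ccc(CO/C=C(\O[Si](C)(C)C)c2c(F)cc(OCOC)cc2OCOC)cc1
F3 | step 9 | (2R,3R)-3-[2,4-bis(methoxymethoxy)-3,5-bis(3-methylbut-2-en-1-yl)phenyl]-1-[2-fluoro-4,6-bis(methoxymethoxy)phenyl]-2-[(4-methoxybenzyl)oxy]-3-[(trimethylsilyl)oxy]propan-1-one | CC(C)=CCc1cc([C@@H](O[Si](C)(C)C)[C@@H](OCc2ccc(OC)cc2)C(=O)c2c(F)cc(OCOC)cc2OCOC)c(OCOC)c(CC=C(C)C)c1OCOC
F0 | step 10 | none | none
F0 | step 11 | none | none
F4 | step 5 | 2-bromobenzene-1,3-diol | Oc1cccc(O)c1Br
F5 | step 5 | 2-bromo-1,3-bis(methoxymethoxy)benzene | COCOc1cccc(OCOC)c1Br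
F6 | step 5 | 1,3-bis(methoxymethoxy)-2-(3-methylbut-2-en-1-yl)benzene | COCOc1cccc(OCOC)c1CC=C(C)C
F7 | step 5 | 1,3-bis(methoxymethoxy)-2,4-bis(3-methylbut-2-en-1-yl)benzene | COCOc1ccc(CC=C(C)C)c(OCOC)c1CC=C(C)C
A1 | alternative 1 | 2,10-dimethylundeca-2,9-dien-6-one | CC(C)=CCCC(=O)CCC=C(C)C
A2 | alternative 1 | diethyl 2-(ethoxymethylidene)propanedioate | CCOC=C(C(=O)OCC)C(=O)OCC
A3 | alternative 1 | ethyl 2,4-dihydroxy-3,5-bis(3-methylbut-2-en-1-yl)benzoate | CCOC(=O)c1cc(CC=C(C)C)c(O)c(CC=C(C)C)c1O
A4 | alternative 2 | 2-[2,4-bis(methoxymethoxy)-3,5-bis(3-methylbut-2-en-1-yl)phenyl]-2-[2-formyl-3,5-bis(methoxymethoxy)phenoxy]acetaldehyde (racemic, configurationally labile) | O=CC(Oc1cc(OCOC)cc(OCOC)c1C=O)c1cc(CC=C(C)C)c(OCOC)c(CC=C(C)C)c1OCOC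
A5 | alternative 2 | (2R,3R)-2-[2,4-bis(methoxymethoxy)-3,5-bis(3-methylbut-2-en-1-yl)phenyl]-3-hydroxy-5,7-bis(methoxymethoxy)-2,3-dihydro-4H-chromen-4-one (identical with 19) | CC(C)=CCc1cc([C@H]2Oc3cc(OCOC)cc(OCOC)c3C(=O)[C@@H]2O)c(OCOC)c(CC=C(C)C)c1OCOC
A6 | alternative 3 | methyl 7-{(4R,5S)-5-[2,4-bis(methoxymethoxy)-3,5-bis(3-methylbut-2-en-1-yl)phenyl]-2,2-dimethyl-1,3-dioxolan-4-yl}-3,5,7-trioxoheptanoate | CC(C)=CCc1cc([C@@H]2OC(C)(C)O[C@H]2C(=O)CC(=O)CC(=O)CC(=O)OC)c(OCOC)c(CC=C(C)C)c1OCOC
A7 | alternative 3 | {(4R,5S)-5-[2,4-bis(methoxymethoxy)-3,5-bis(3-methylbut-2-en-1-yl)phenyl]-2,2-dimethyl-1,3-dioxolan-4-yl}(2,4,6-trihydroxyphenyl)methanone | CC(C)=CCc1cc([C@@H]2OC(C)(C)O[C@H]2C(=O)c3c(O)cc(O)cc3O)c(OCOC)c(CC=C(C)C)c1OCOC
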